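**Plan**
- Retrosynthesis: the two ester C–O bonds (aryl angelate, primary tiglate) and the oxirane O–CH2 bond are cut first, then the arene itself at C4–C5, C6–C1 and C1–C2 (C1 = acyloxy carbon).
- Enabling feature: the benzene ring is a hydroquinone with differentiated oxygens (OMe on C4, acyloxy on C1), CH3 on C3 beside the methoxy and the quaternary side chain on C6 beside the acyloxy group. This is the imprint of a methoxy(isopropenyl)carbene unit (C4, C3, C2), one CO (C1) and a terminal alkyne (C5, C6).
- Forward: enynol → epoxy alcohol → ether-differentiated diol → acetonide alkyne; carbene complex in one step; benzannulation builds the arene (ring one); then phenol angelate, acetonide removal, mesylate, oxirane closure (ring two), ether removal, tiglate.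
- Stereochemistry: the single stereocentre is set by a Sharpless epoxidation before the arene exists. It is quaternary, and its two CH2O arms are kept apart by a benzyl-type ether that cannot migrate until the oxirane is closed, so no acyl shift can scramble it. The Z and E ester geometries come in with angelic and tiglic acid.

Key step: step 6

Remark: the empirical facial rule of the Sharpless epoxidation (D-(−)-tartrate turns allyl alcohol into (R)-glycidol) is assumed to hold for the 2-alkynyl allylic alcohol made in step 1.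

**Route**

Step 1
Reactants: 1 2-bromoprop-2-en-1-ol; 2 ethynyltrimethylsilane
Product: 3 2-methylidene-4-(trimethylsilyl)but-3-yn-1-ol
Conditions: PdCl2(PPh3)2 (2 mol%), CuI (4 mol%), Et3N, THF, rt
Reagents that add atoms: none
Why: Sonogashira coupling (oxidative addition of the vinyl C–Br bond to zerovalent palladium, transmetalation from the copper acetylide, reductive elimination) runs at room temperature on vinyl bromides and tolerates the free hydroxyl.

Step 2
Reactants: 3 2-methylidene-4-(trimethylsilyl)but-3-yn-1-ol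
Product: 4 [(2R)-2-[(trimethylsilyl)ethynyl]oxiran-2-yl]methanol
Conditions: Ti(OiPr)4 (20 mol%), D-(−)-diisopropyl tartrate (24 mol%), t-BuOOH, 4 Å MS, CH2Cl2, −20 °C
Reagents that add atoms: tert-butyl hydroperoxide, CC(C)(C)OO
Why: Sharpless asymmetric epoxidation delivers the peroxide oxygen within the titanium–tartrate–allylic alkoxide complex to one alkene face only; D-(−)-tartrate should select the face that gives the (R)-glycidol-type arrangement (alkynyl in the place of H), and the alkyne, having no directing hydroxyl of its own, should stay untouched.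

Step 3
Reactants: 4 [(2R)-2-[(trimethylsilyl)ethynyl]oxiran-2-yl]methanol
Product: 6 (2R)-2-ethynyl-3-[(4-methoxyphenyl)methoxy]propane-1,2-diol, via [(2R)-2-ethynyloxiran-2-yl]methanol 5 (not isolated)
Conditions: 4-MeOC6H4CH2OH (excess), NaH (less than the alcohol), THF/DMPU, 0 → 65 °C; then H2O
Reagents that add atoms: 4-methoxybenzyl alcohol, COc1ccc(CO)cc1
Why: The alkoxide first cleaves the C–Si bond and then opens the oxirane by SN2 attack at its unsubstituted CH2, so the C–O bond at the quaternary carbon is never broken and the configuration should be retained (a Payne shift in this system only regenerates the same compound).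

Step 4
Reactants: 6 (2R)-2-ethynyl-3-[(4-methoxyphenyl)methoxy]propane-1,2-diol
Product: 7 (4S)-4-ethynyl-4-{[(4-methoxyphenyl)methoxy]methyl}-2,2-dimethyl-1,3-dioxolane
Conditions: Me2C(OMe)2, PPTS (cat.), acetone, rt
Reagents that add atoms: 2,2-dimethoxypropane, COC(C)(C)OC
Why: Acid-catalysed transketalisation can only engage the free 1,2-diol (the third oxygen is etherified), giving one dioxolane without touching any bond at the stereocentre.

Step 5
Reactants: 8 2-bromopropene; 9 chromium hexacarbonyl
Product: 12 pentacarbonyl[methoxy(prop-1-en-2-yl)carbene]chromium, via isopropenyllithium 10 (not isolated), via lithium pentacarbonyl(2-methylprop-2-enoyl)chromate 11 (not isolated)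
Conditions: t-BuLi (2 equiv), Et2O, −78 °C; 9, Et2O, −78 °C → rt; then Me3OBF4, CH2Cl2, 0 °C
Reagents that add atoms: trimethyloxonium tetrafluoroborate, C[O+](C)C.F[B-](F)(F)F
Why: Fischer carbene synthesis: the vinyllithium from bromine–lithium exchange adds to a CO ligand of Cr(CO)6 and the resulting acylchromate is O-methylated by the hard oxonium salt.

Step 6
Reactants: 12 pentacarbonyl[methoxy(prop-1-en-2-yl)carbene]chromium; 7 (4S)-4-ethynyl-4-{[(4-methoxyphenyl)methoxy]methyl}-2,2-dimethyl-1,3-dioxolane
Product: 14 2-[(4S)-4-{[(4-methoxyphenyl)methoxy]methyl}-2,2-dimethyl-1,3-dioxolan-4-yl]-4-methoxy-5-methylphenol, via its tricarbonylchromium η6-arene complex 13 (not isolated)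
Conditions: THF, 50 °C, Ar; then air, MeCN, rt
Reagents that add atoms: none
Why: Thermal loss of one CO from 12 lets the alkyne bind and insert into the Cr=C bond with its CH carbon joined to the carbene carbon; CO insertion then gives a chromium-bound dienylketene, so the three new ring bonds are carbene C–alkyne CH, substituted alkyne C–CO carbon and CO carbon–isopropenyl CH2. This is the Dötz benzannulation of an alkenyl(alkoxy) Fischer carbene complex with a terminal alkyne, the best-behaved variant of that reaction. The one ring closes by 6π electrocyclisation of the metal-bound dienylketene (ketene carbon to the isopropenyl terminus), and enolisation of the cyclohexadienone gives the phenol with methoxy and hydroxyl already differentiated. No stereocentre is formed; the quaternary carbon of 7 bears no hydrogen and lies outside the reacting π system, so its configuration should be carried over unchanged. The step needs regioselective insertion, which the terminal alkyne secures: the bulky dioxolanyl group should end up next to the CO-derived carbon (ortho to OH) and the alkyne CH next to the methoxy-bearing carbon. Freeing the arene from Cr(CO)3 with air and not with a strong oxidant should keep the 4-methoxyphenol from going on to the quinone.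

Step 7
Reactants: 14 2-[(4S)-4-{[(4-methoxyphenyl)methoxy]methyl}-2,2-dimethyl-1,3-dioxolan-4-yl]-4-methoxy-5-methylphenol; 15 angelic acid
Product: 17 2-[(4S)-4-{[(4-methoxyphenyl)methoxy]methyl}-2,2-dimethyl-1,3-dioxolan-4-yl]-4-methoxy-5-methylphenyl (2Z)-2-methylbut-2-enoate, via angelic 2,4,6-trichlorobenzoic anhydride 16 (not isolated)
Conditions: 15, 2,4,6-Cl3C6H2COCl, Et3N, PhMe, rt; then 14, 60 °C
Reagents that add atoms: none
Why: Yamaguchi-type mixed-anhydride acylation: the phenoxide attacks the unshielded angeloyl carbonyl, and leaving out a nucleophilic acyl-transfer catalyst should avoid Z → E isomerisation of the angelate.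

Step 8
Reactants: 17 2-[(4S)-4-{[(4-methoxyphenyl)methoxy]methyl}-2,2-dimethyl-1,3-dioxolan-4-yl]-4-methoxy-5-methylphenyl (2Z)-2-methylbut-2-enoate
Product: 18 2-{(2R)-1,2-dihydroxy-3-[(4-methoxyphenyl)methoxy]propan-2-yl}-4-methoxy-5-methylphenyl (2Z)-2-methylbut-2-enoate
Conditions: AcOH/H2O (4:1), 40 °C
Reagents that add atoms: none
Why: Acid hydrolysis of the isopropylidene ketal goes through the oxocarbenium ion at the ketal carbon, so the C–O bonds at the stereocentre stay intact, and the benzyl-type ether and the aryl ester should survive aqueous acetic acid.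

Step 9
Reactants: 18 2-{(2R)-1,2-dihydroxy-3-[(4-methoxyphenyl)methoxy]propan-2-yl}-4-methoxy-5-methylphenyl (2Z)-2-methylbut-2-enoate
Product: 19 2-{(2S)-2-hydroxy-1-[(methanesulfonyl)oxy]-3-[(4-methoxyphenyl)methoxy]propan-2-yl}-4-methoxy-5-methylphenyl (2Z)-2-methylbut-2-enoate
Conditions: MsCl, Et3N, CH2Cl2, −20 °C
Reagents that add atoms: methanesulfonyl chloride, CS(=O)(=O)Cl
Why: Sulfonylation (via sulfene) should take the only primary hydroxyl and leave the hindered tertiary benzylic one free.

Step 10
Reactants: 19 2-{(2S)-2-hydroxy-1-[(methanesulfonyl)oxy]-3-[(4-methoxyphenyl)methoxy]propan-2-yl}-4-methoxy-5-methylphenyl (2Z)-2-methylbut-2-enoate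
Product: 20 4-methoxy-2-[(2R)-2-{[(4-methoxyphenyl)methoxy]methyl}oxiran-2-yl]-5-methylphenyl (2Z)-2-methylbut-2-enoate
Conditions: NaH, THF, 0 °C
Reagents that add atoms: none
Why: Intramolecular Williamson etherification (3-exo-tet): the tertiary alkoxide displaces the neighbouring primary mesylate, the stereocentre carries the nucleophilic oxygen and is not the carbon attacked, and this fast closure should outrun acyl transfer from the hindered aryl angelate.

Step 11
Reactants: 20 4-methoxy-2-[(2R)-2-{[(4-methoxyphenyl)methoxy]methyl}oxiran-2-yl]-5-methylphenyl (2Z)-2-methylbut-2-enoate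
Product: 21 2-[(2S)-2-(hydroxymethyl)oxiran-2-yl]-4-methoxy-5-methylphenyl (2Z)-2-methylbut-2-enoate
Conditions: DDQ, CH2Cl2/pH 7 phosphate buffer, 0 °C → rt
Reagents that add atoms: none
Why: Oxidative cleavage of the 4-methoxybenzyl ether by DDQ (benzylic hydride abstraction, hydrolysis of the oxocarbenium ion) is selective for the ether-activated benzylic CH2, and the buffer should protect the oxirane.

Step 12
Reactants: 21 2-[(2S)-2-(hydroxymethyl)oxiran-2-yl]-4-methoxy-5-methylphenyl (2Z)-2-methylbut-2-enoate; 22 tiglic acid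
Product: 23 {(2R)-2-[5-methoxy-4-methyl-2-{[(2Z)-2-methylbut-2-enoyl]oxy}phenyl]oxiran-2-yl}methyl (2E)-2-methylbut-2-enoate
Conditions: 22, DCC, DMAP (cat.), CH2Cl2, 0 °C → rt
Reagents that add atoms: none
Why: Steglich esterification of the primary alcohol with the thermodynamically stable E-acid under near-neutral conditions should spare the oxirane and the aryl angelate; the arms are now constitutionally different, so the stereocentre is safe.

**Compound list**

1 | 2-bromoprop-2-en-1-ol | OCC(Br)=C | starting material
2 | ethynyltrimethylsilane | C#C[Si](C)(C)C | starting material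
3 | 2-methylidene-4-(trimethylsilyl)but-3-yn-1-ol | OCC(=C)C#C[Si](C)(C)C | intermediate
4 | [(2R)-2-[(trimethylsilyl)ethynyl]oxiran-2-yl]methanol | C[Si](C)(C)C#C[C@@]1(CO)CO1 | intermediate
5 | [(2R)-2-ethynyloxiran-2-yl]methanol | C#C[C@@]1(CO)CO1 | intermediate (not isolated)
6 | (2R)-2-ethynyl-3-[(4-methoxyphenyl)methoxy]propane-1,2-diol | C#C[C@@](O)(CO)COCc1ccc(OC)cc1 | intermediate
7 | (4S)-4-ethynyl-4-{[(4-methoxyphenyl)methoxy]methyl}-2,2-dimethyl-1,3-dioxolane | C#C[C@]1(COCc2ccc(OC)cc2)COC(C)(C)O1 | intermediate
8 | 2-bromopropene | CC(Br)=C | starting material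
9 | chromium hexacarbonyl Cr(CO)6 | O=C=[Cr](=C=O)(=C=O)(=C=O)(=C=O)=C=O | starting material
10 | isopropenyllithium | [Li]C(C)=C | intermediate (not isolated)
11 | lithium pentacarbonyl(2-methylprop-2-enoyl)chromate | [Li+].[O-]C(C(C)=C)=[Cr](=C=O)(=C=O)(=C=O)(=C=O)=C=O | intermediate (not isolated)
12 | pentacarbonyl[methoxy(prop-1-en-2-yl)carbene]chromium | COC(C(C)=C)=[Cr](=C=O)(=C=O)(=C=O)(=C=O)=C=O | intermediate
13 | tricarbonylchromium η6-arene complex of phenol 14 | Oc1cc(C)c(OC)cc1[C@]1(COCc2ccc(OC)cc2)COC(C)(C)O1.O=C=[Cr](=C=O)=C=O | intermediate (not isolated)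
14 | 2-[(4S)-4-{[(4-methoxyphenyl)methoxy]methyl}-2,2-dimethyl-1,3-dioxolan-4-yl]-4-methoxy-5-methylphenol | Oc1cc(C)c(OC)cc1[C@]1(COCc2ccc(OC)cc2)COC(C)(C)O1 | intermediate
15 | angelic acid [(2Z)-2-methylbut-2-enoic acid] | C/C=C(/C)C(O)=O | starting material
16 | angelic 2,4,6-trichlorobenzoic anhydride | C/C=C(/C)C(=O)OC(=O)c1c(Cl)cc(Cl)cc1Cl | intermediate (not isolated)
17 | 2-[(4S)-4-{[(4-methoxyphenyl)methoxy]methyl}-2,2-dimethyl-1,3-dioxolan-4-yl]-4-methoxy-5-methylphenyl (2Z)-2-methylbut-2-enoate | C/C=C(/C)C(=O)Oc1cc(C)c(OC)cc1[C@]1(COCc2ccc(OC)cc2)COC(C)(C)O1 | intermediate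
18 | 2-{(2R)-1,2-dihydroxy-3-[(4-methoxyphenyl)methoxy]propan-2-yl}-4-methoxy-5-methylphenyl (2Z)-2-methylbut-2-enoate | C/C=C(/C)C(=O)Oc1cc(C)c(OC)cc1[C@@](O)(CO)COCc1ccc(OC)cc1 | intermediate
19 | 2-{(2S)-2-hydroxy-1-[(methanesulfonyl)oxy]-3-[(4-methoxyphenyl)methoxy]propan-2-yl}-4-methoxy-5-methylphenyl (2Z)-2-methylbut-2-enoate | C/C=C(/C)C(=O)Oc1cc(C)c(OC)cc1[C@@](O)(COS(C)(=O)=O)COCc1ccc(OC)cc1 | intermediate
20 | 4-methoxy-2-[(2R)-2-{[(4-methoxyphenyl)methoxy]methyl}oxiran-2-yl]-5-methylphenyl (2Z)-2-methylbut-2-enoate | C/C=C(/C)C(=O)Oc1cc(C)c(OC)cc1[C@]1(COCc2ccc(OC)cc2)CO1 | intermediate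
21 | 2-[(2S)-2-(hydroxymethyl)oxiran-2-yl]-4-methoxy-5-methylphenyl (2Z)-2-methylbut-2-enoate | C/C=C(/C)C(=O)Oc1cc(C)c(OC)cc1[C@]1(CO)CO1 | intermediate
22 | tiglic acid [(2E)-2-methylbut-2-enoic acid] | C/C=C(C)/C(O)=O | starting material
23 | {(2R)-2-[5-methoxy-4-methyl-2-{[(2Z)-2-methylbut-2-enoyl]oxy}phenyl]oxiran-2-yl}methyl (2E)-2-methylbut-2-enoate (CNP0103045.2) | C/C=C(/C)C(=O)Oc1cc(C)c(OC)cc1[C@]1(COC(=O)/C(C)=C/C)CO1 | target

**Count and risks**

Total: 12 steps. Longest linear sequence: 11 steps (steps 1–4, then 6–12); the carbene branch adds step 5.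

Risk 1, step 6 (benzannulation).
- What may go wrong: alkyne insertion may be slow because the reacting alkyne carbon sits next to a fully substituted carbon, so carbene decomposition or non-aromatising channels could compete; the electron-rich phenol could also be over-oxidised during decomplexation.
- Fallback (sets out from 3, returns at 21): the same ring construction is run on a flat enyne and the stereocentre is set afterwards on the arene.
- Silylation of 3 (TBSCl, imidazole, DMF) should give tert-butyldimethyl{[2-methylidene-4-(trimethylsilyl)but-3-yn-1-yl]oxy}silane F1, and K2CO3 in MeOH should free the alkyne to tert-butyldimethyl[(2-methylidenebut-3-yn-1-yl)oxy]silane F2.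
- Heated with 12 in THF, this enyne (sp2 carbon in place of the quaternary one) should insert readily and give, through the tricarbonylchromium η6-arene complex F3 and air, 2-{3-[(tert-butyldimethylsilyl)oxy]prop-1-en-2-yl}-4-methoxy-5-methylphenol F4.
- Acylation with 16 as in step 7 should give 2-{3-[(tert-butyldimethylsilyl)oxy]prop-1-en-2-yl}-4-methoxy-5-methylphenyl (2Z)-2-methylbut-2-enoate F5, and HF·pyridine should give 2-(3-hydroxyprop-1-en-2-yl)-4-methoxy-5-methylphenyl (2Z)-2-methylbut-2-enoate F6.
- Sharpless epoxidation of this 2-arylallyl alcohol with Ti(OiPr)4, L-(+)-diisopropyl tartrate and t-BuOOH (the tartrate that gives (S)-glycidol) should deliver 21 directly; step 12 then follows.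

Risk 2, step 2 (asymmetric epoxidation of the enynol).
- What may go wrong: oxygen transfer to an alkene deactivated by the cross-conjugated alkyne may be slow, which would erode facial selectivity; titanium-promoted opening of the 2,2-disubstituted epoxy alcohol could add to the loss.
- Fallback (sets out from 1, returns at 6): the epoxidation is done before the alkyne exists, on an electron-richer 2-(alkoxymethyl)allyl alcohol.
- Etherification of 1 (NaH, 4-MeOC6H4CH2Cl, THF) should give 1-{[(2-bromoprop-2-en-1-yl)oxy]methyl}-4-methoxybenzene F7, and Stille coupling with Bu3SnCH2OH under Pd(PPh3)4 in dioxane should give 2-{[(4-methoxyphenyl)methoxy]methyl}prop-2-en-1-ol F8.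
- Sharpless epoxidation with D-(−)-diisopropyl tartrate should give [(2R)-2-{[(4-methoxyphenyl)methoxy]methyl}oxiran-2-yl]methanol F9.
- Dess–Martin oxidation should give (2R)-2-{[(4-methoxyphenyl)methoxy]methyl}oxirane-2-carbaldehyde F10, and Ohira–Bestmann homologation (dimethyl (1-diazo-2-oxopropyl)phosphonate, K2CO3, MeOH) should give (2R)-2-ethynyl-2-{[(4-methoxyphenyl)methoxy]methyl}oxirane F11.
- KOH in aqueous DMSO should open the oxirane at its CH2 with retention at the quaternary carbon and give 6; step 4 then follows.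

Risk 3, step 10 (oxirane closure).
- What may go wrong: the angeloyl group may transfer from the phenolic oxygen to the tertiary alkoxide through a six-membered transition state, and the freed phenoxide would then attack the mesylate-bearing carbon.
- Fallback (sets out from 18, returns at 20): Mitsunobu cyclodehydration of the diol (PPh3, diisopropyl azodicarboxylate, THF) activates the primary hydroxyl as its oxyphosphonium ion and lets the tertiary hydroxyl close the ring without a free alkoxide; it also replaces step 9 and forms no new isolated compound.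

**Further compounds**

F1 | step 6 | tert-butyldimethyl{[2-methylidene-4-(trimethylsilyl)but-3-yn-1-yl]oxy}silane | C=C(CO[Si](C)(C)C(C)(C)C)C#C[Si](C)(C)C
F2 | step 6 | tert-butyldimethyl[(2-methylidenebut-3-yn-1-yl)oxy]silane | C=C(CO[Si](C)(C)C(C)(C)C)C#C
F3 | step 6 | tricarbonylchromium η6-arene complex of phenol F4 | Oc1cc(C)c(OC)cc1C(=C)CO[Si](C)(C)C(C)(C)C.O=C=[Cr](=C=O)=C=O
F4 | step 6 | 2-{3-[(tert-butyldimethylsilyl)oxy]prop-1-en-2-yl}-4-methoxy-5-methylphenol | Oc1cc(C)c(OC)cc1C(=C)CO[Si](C)(C)C(C)(C)C
F5 | step 6 | 2-{3-[(tert-butyldimethylsilyl)oxy]prop-1-en-2-yl}-4-methoxy-5-methylphenyl (2Z)-2-methylbut-2-enoate | C/C=C(/C)C(=O)Oc1cc(C)c(OC)cc1C(=C)CO[Si](C)(C)C(C)(C)C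
F6 | step 6 | 2-(3-hydroxyprop-1-en-2-yl)-4-methoxy-5-methylphenyl (2Z)-2-methylbut-2-enoate | C/C=C(/C)C(=O)Oc1cc(C)c(OC)cc1C(=C)CO
F7 | step 2 | 1-{[(2-bromoprop-2-en-1-yl)oxy]methyl}-4-methoxybenzene | C=C(Br)COCc1ccc(OC)cc1
F8 | step 2 | 2-{[(4-methoxyphenyl)methoxy]methyl}prop-2-en-1-ol | C=C(CO)COCc1ccc(OC)cc1
F9 | step 2 | [(2R)-2-{[(4-methoxyphenyl)methoxy]methyl}oxiran-2-yl]methanol | OC[C@]1(COCc2ccc(OC)cc2)CO1
F10 | step 2 | (2R)-2-{[(4-methoxyphenyl)methoxy]methyl}oxirane-2-carbaldehyde | O=C[C@]1(COCc2ccc(OC)cc2)CO1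
F11 | step 2 | (2R)-2-ethynyl-2-{[(4-methoxyphenyl)methoxy]methyl}oxirane | C#C[C@]1(COCc2ccc(OC)cc2)CO1
F0 | step 10 | none | none
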